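**Retrosynthetic overview**

1. The E-trisubstituted olefin and the arene come last: Zr-catalysed methylalumination of a terminal alkyne on the finished core, then Pd coupling with an ortho-(methoxymethoxy)benzyl chloride made from o-cresol.
2. Key disconnection C3a–C4: an iron-hydride hydrogen atom transfer turns the cyclopentene of an acyclic β-hydroxy nitrile into the tertiary C3a radical, which closes 6-exo onto C≡N. This gives the second quaternary centre, the cis ring fusion and, after hydrolysis, the C4 ketone.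
3. The β-hydroxy nitrile: C5 by epoxide alkylation with 2,2-dimethyloxirane, C6 by reagent-controlled allenylboration of a β-ketonitrile.
4. The β-ketonitrile: acetonitrile plus the ester from a Johnson–Claisen rearrangement that transfers CBS-set carbinol chirality to C7a.
5. Ring order: the five-membered ring is bought (2,3-dimethylcyclopent-2-enone); the six-membered ring is closed by the radical step.

Assumption: atom labels follow octahydro-4H-inden-4-one numbering (C3a/C7a ring fusion, C4 ketone, C5, C6 carbinol); the target is the (3aR,5R,6R,7aR) isomer with an E side-chain olefin; the chiral allenylborane of step 4 is a reagent whose C3 unit comes from propargyl bromide.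

**Route**

Step 1
Reactants: 1 2,3-dimethylcyclopent-2-en-1-one
Product: 2 (1R)-2,3-dimethylcyclopent-2-en-1-ol
Conditions: (S)-1-methyl-3,3-diphenyltetrahydro-1H,3H-pyrrolo[1,2-c][1,3,2]oxazaborole (10 mol%), BH3·SMe2 (0.7 equiv), THF, −20 °C; MeOH
Reagents that add atoms: none
Why: Corey–Bakshi–Shibata reduction, in which the olefinic arm of the enone acts as the large group so that hydride is delivered to one carbonyl face and C1 is set as R (about 90–95% ee expected for an α-substituted cyclopentenone).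

Step 2
Reactants: 2 (1R)-2,3-dimethylcyclopent-2-en-1-ol; 3 trimethyl orthoacetate
Product: 6 methyl 2-[(1R)-1,2-dimethylcyclopent-2-en-1-yl]acetate, via mixed orthoester 4 (not isolated), via ketene acetal 5 (not isolated)
Conditions: EtCO2H (5 mol%), xylene, 140 °C, MeOH distilled off
Reagents that add atoms: none
Why: Johnson–Claisen [3,3]-sigmatropic rearrangement, suprafacial across the ring, so the carbinol configuration is transferred to the new quaternary carbon (future C7a, R) and the olefin moves to the future C3a=C3 position.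

Step 3
Reactants: 6 methyl 2-[(1R)-1,2-dimethylcyclopent-2-en-1-yl]acetate; 7 acetonitrile
Product: 9 4-[(1R)-1,2-dimethylcyclopent-2-en-1-yl]-3-oxobutanenitrile, via lithioacetonitrile 8 (not isolated)
Conditions: LiN(i-Pr)2 (2.2 equiv), THF, −78 °C; then 6, −78 → 0 °C; aq. NH4Cl
Reagents that add atoms: none
Why: Claisen-type acylation of lithioacetonitrile by the methyl ester, stopped at the ketone stage because the β-ketonitrile is deprotonated as it forms; no stereocentre is created.

Step 4
Reactants: 9 4-[(1R)-1,2-dimethylcyclopent-2-en-1-yl]-3-oxobutanenitrile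
Product: 10 (3R)-3-{[(1R)-1,2-dimethylcyclopent-2-en-1-yl]methyl}-3-hydroxyhex-5-ynenitrile
Conditions: B-allenyl-10-phenyl-9-borabicyclo[3.3.2]decane (1.3 equiv, the antipode that adds to the Si face, CH2CN ranked above the ring CH2), Et2O, −78 °C; pH 7 buffer
Reagents that add atoms: B-allenyl-10-phenyl-9-borabicyclo[3.3.2]decane, C=C=CB1C(c2ccccc2)C2CCCC1CCC2
Why: Soderquist-type asymmetric allenylboration through a closed six-membered SE2′ transition state gives the homopropargylic tertiary alcohol, and reagent control (small CH2CN arm against the neopentyl-like arm) sets C6 as R because the remote quaternary centre exerts no facial bias.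

Step 5
Reactants: 10 (3R)-3-{[(1R)-1,2-dimethylcyclopent-2-en-1-yl]methyl}-3-hydroxyhex-5-ynenitrile; 11 2,2-dimethyloxirane
Product: 13 (3R)-3-{[(1R)-1,2-dimethylcyclopent-2-en-1-yl]methyl}-3-hydroxy-2-(2-hydroxy-2-methylpropyl)hex-5-ynenitrile (C2 epimers), via trilithio derivative 12 (not isolated)
Conditions: LiN(i-Pr)2 (3.3 equiv), THF, −78 °C; 11 (2 equiv), −78 → −10 °C; cold aq. NH4Cl
Reagents that add atoms: none
Why: Alkylation of a β-hydroxy nitrile polyanion (OH, alkyne C–H and α-cyano C–H removed), whose nitrile-stabilised carbanion opens the epoxide at its CH2 end by SN2; C5 forms as a mixture that is corrected in step 6.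

Step 6
Reactants: 13 (3R)-3-{[(1R)-1,2-dimethylcyclopent-2-en-1-yl]methyl}-3-hydroxy-2-(2-hydroxy-2-methylpropyl)hex-5-ynenitrile
Product: 15 (3aR,5R,6R,7aR)-6-hydroxy-5-(2-hydroxy-2-methylpropyl)-3a,7a-dimethyl-6-(prop-2-yn-1-yl)octahydro-4H-inden-4-one, via cyclic ketimine 14 (not isolated)
Conditions: Fe(acac)3 (30 mol%), PhSiH3 (3 equiv), EtOH, 60 °C, argon; then 10% aq. oxalic acid, THF, 20 °C
Reagents that add atoms: water, O
Why: Mukaiyama-type metal-hydride hydrogen atom transfer to the trisubstituted ring olefin gives the tertiary C3a radical, which adds 6-exo-dig to the nitrile (the intended, polarity-matched acceptor on a branched carbon) from the face of its own tether, so the ring fusion is cis (C3a R, both methyls cis); the iminyl radical is reduced to the ketimine, whose enamine tautomerism and hydrolysis give the C4 ketone with the C5 chain equatorial (R), trans to the propargyl group.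

Step 7
Reactants: 16 2-methylphenol
Product: 17 4-bromo-2-methylphenol
Conditions: N-bromosuccinimide (1.0 equiv), MeCN, −10 °C
Reagents that add atoms: N-bromosuccinimide, O=C1CCC(=O)N1Br
Why: Electrophilic aromatic bromination para to the hydroxyl group; no stereocentre.

Step 8
Reactants: 17 4-bromo-2-methylphenol
Product: 18 4-methoxy-2-methylphenol
Conditions: NaOMe (4 equiv), CuI (10 mol%), MeOH/DMF, 110 °C
Reagents that add atoms: sodium methoxide, C[O-].[Na+]
Why: Copper-catalysed Ullmann-type methoxylation of the aryl bromide, tolerated by the phenoxide.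

Step 9
Reactants: 18 4-methoxy-2-methylphenol
Product: 19 4-methoxy-1-(methoxymethoxy)-2-methylbenzene
Conditions: MeOCH2Cl, i-Pr2NEt, CH2Cl2, 0 → 20 °C
Reagents that add atoms: chloromethyl methyl ether, COCCl
Why: O-Alkylation of the phenol (Williamson type) installs a MOM group that protects the phenol and directs the next metalation.

Step 10
Reactants: 19 4-methoxy-1-(methoxymethoxy)-2-methylbenzene
Product: 21 [5-methoxy-2-(methoxymethoxy)-3-methylphenyl]methanol, via aryllithium 20 (not isolated)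
Conditions: n-BuLi (1.2 equiv), TMEDA, Et2O, 0 °C; (CH2O)n; aq. NH4Cl
Reagents that add atoms: formaldehyde (as paraformaldehyde), C=O
Why: Directed ortho-metalation by the OMOM group at the only free position next to it, then hydroxymethylation of the aryllithium.

Step 11
Reactants: 21 [5-methoxy-2-(methoxymethoxy)-3-methylphenyl]methanol
Product: 22 1-(chloromethyl)-5-methoxy-2-(methoxymethoxy)-3-methylbenzene
Conditions: PPh3, N-chlorosuccinimide, THF, 0 °C
Reagents that add atoms: N-chlorosuccinimide, O=C1CCC(=O)N1Cl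
Why: Appel-type chlorination of the benzylic alcohol under neutral conditions that leave the MOM acetal intact.

Step 12
Reactants: 15 (3aR,5R,6R,7aR)-6-hydroxy-5-(2-hydroxy-2-methylpropyl)-3a,7a-dimethyl-6-(prop-2-yn-1-yl)octahydro-4H-inden-4-one; 22 1-(chloromethyl)-5-methoxy-2-(methoxymethoxy)-3-methylbenzene
Product: 24 (3aR,5R,6R,7aR)-6-hydroxy-5-(2-hydroxy-2-methylpropyl)-6-{(2E)-4-[5-methoxy-2-(methoxymethoxy)-3-methylphenyl]-2-methylbut-2-en-1-yl}-3a,7a-dimethyloctahydro-4H-inden-4-one, via alkenylalane 23 (not isolated)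
Conditions: Me3Al (6 equiv), Cp2ZrCl2 (20 mol%), H2O (1.5 equiv), CH2Cl2, −23 °C; then 22, Pd(PPh3)4 (5 mol%), THF, 20 °C
Reagents that add atoms: trimethylaluminium, C[Al](C)C
Why: Negishi zirconium-catalysed syn-carboalumination (methyl to the internal alkyne carbon) followed by palladium-catalysed coupling of the alkenylalane with the benzylic chloride with retention fixes the E-trisubstituted olefin and touches no stereocentre.

Step 13
Reactants: 24 (3aR,5R,6R,7aR)-6-hydroxy-5-(2-hydroxy-2-methylpropyl)-6-{(2E)-4-[5-methoxy-2-(methoxymethoxy)-3-methylphenyl]-2-methylbut-2-en-1-yl}-3a,7a-dimethyloctahydro-4H-inden-4-one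
Product: 25 (3aR,5R,6R,7aR)-6-hydroxy-6-[(2E)-4-(2-hydroxy-5-methoxy-3-methylphenyl)-2-methylbut-2-en-1-yl]-5-(2-hydroxy-2-methylpropyl)-3a,7a-dimethyloctahydro-4H-inden-4-one
Conditions: ZnBr2 (1.5 equiv), n-PrSH (3 equiv), CH2Cl2, 0 °C, 10 min
Reagents that add atoms: none
Why: Lewis acid-assisted thiolysis of the aryl MOM acetal under non-protic conditions that spare the tertiary β-hydroxy ketone and the olefin; no stereocentre is touched.

**Compound list**

1 | 2,3-dimethylcyclopent-2-en-1-one | CC1=C(C)C(=O)CC1 | starting material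
2 | (1R)-2,3-dimethylcyclopent-2-en-1-ol | O[C@@H]1CCC(C)=C1C | intermediate
3 | trimethyl orthoacetate | CC(OC)(OC)OC | starting material
4 | mixed orthoester, (1R)-1-(1,1-dimethoxyethoxy)-2,3-dimethylcyclopent-2-ene | CC(OC)(OC)O[C@@H]1CCC(C)=C1C | intermediate
5 | ketene acetal, (1R)-1-[(1-methoxyethenyl)oxy]-2,3-dimethylcyclopent-2-ene | C=C(OC)O[C@@H]1CCC(C)=C1C | intermediate
6 | methyl 2-[(1R)-1,2-dimethylcyclopent-2-en-1-yl]acetate | COC(=O)C[C@@]1(C)CCC=C1C | intermediate
7 | acetonitrile | CC#N | starting material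
8 | lithioacetonitrile | [Li]CC#N | intermediate
9 | 4-[(1R)-1,2-dimethylcyclopent-2-en-1-yl]-3-oxobutanenitrile | N#CCC(=O)C[C@@]1(C)CCC=C1C | intermediate
10 | (3R)-3-{[(1R)-1,2-dimethylcyclopent-2-en-1-yl]methyl}-3-hydroxyhex-5-ynenitrile | C#CC[C@](O)(CC#N)C[C@@]1(C)CCC=C1C | intermediate
11 | 2,2-dimethyloxirane | CC1(C)CO1 | starting material
12 | trilithio derivative of 10 | [Li]C#CC[C@](O[Li])(C([Li])C#N)C[C@@]1(C)CCC=C1C | intermediate
13 | (3R)-3-{[(1R)-1,2-dimethylcyclopent-2-en-1-yl]methyl}-3-hydroxy-2-(2-hydroxy-2-methylpropyl)hex-5-ynenitrile (C2 epimers) | C#CC[C@](O)(C(CC(C)(C)O)C#N)C[C@@]1(C)CCC=C1C | intermediate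
14 | cyclic ketimine, (3aR,6R,7aR)-6-hydroxy-5-(2-hydroxy-2-methylpropyl)-4-imino-3a,7a-dimethyl-6-(prop-2-yn-1-yl)octahydro-1H-indene | C#CC[C@@]1(O)C[C@@]2(C)CCC[C@@]2(C)C(=N)C1CC(C)(C)O | intermediate
15 | (3aR,5R,6R,7aR)-6-hydroxy-5-(2-hydroxy-2-methylpropyl)-3a,7a-dimethyl-6-(prop-2-yn-1-yl)octahydro-4H-inden-4-one | C#CC[C@@]1(O)C[C@@]2(C)CCC[C@@]2(C)C(=O)[C@@H]1CC(C)(C)O | intermediate
16 | 2-methylphenol | Cc1ccccc1O | starting material
17 | 4-bromo-2-methylphenol | Cc1cc(Br)ccc1O | intermediate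
18 | 4-methoxy-2-methylphenol | COc1ccc(O)c(C)c1 | intermediate
19 | 4-methoxy-1-(methoxymethoxy)-2-methylbenzene | COCOc1ccc(OC)cc1C | intermediate
20 | [5-methoxy-2-(methoxymethoxy)-3-methylphenyl]lithium | [Li]c1cc(OC)cc(C)c1OCOC | intermediate
21 | [5-methoxy-2-(methoxymethoxy)-3-methylphenyl]methanol | COCOc1c(C)cc(OC)cc1CO | intermediate
22 | 1-(chloromethyl)-5-methoxy-2-(methoxymethoxy)-3-methylbenzene | COCOc1c(C)cc(OC)cc1CCl | intermediate
23 | (E)-alkenyl(dimethyl)alane of 15 (hydroxyls as dimethylaluminium alkoxides) | C[Al](C)/C=C(\C)C[C@@]1(O[Al](C)C)C[C@@]2(C)CCC[C@@]2(C)C(=O)[C@@H]1CC(C)(C)O[Al](C)C | intermediate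
24 | (3aR,5R,6R,7aR)-6-hydroxy-5-(2-hydroxy-2-methylpropyl)-6-{(2E)-4-[5-methoxy-2-(methoxymethoxy)-3-methylphenyl]-2-methylbut-2-en-1-yl}-3a,7a-dimethyloctahydro-4H-inden-4-one | COCOc1c(C)cc(OC)cc1C/C=C(\C)C[C@@]2(O)C[C@@]3(C)CCC[C@@]3(C)C(=O)[C@@H]2CC(C)(C)O | intermediate
25 | (3aR,5R,6R,7aR)-6-hydroxy-6-[(2E)-4-(2-hydroxy-5-methoxy-3-methylphenyl)-2-methylbut-2-en-1-yl]-5-(2-hydroxy-2-methylpropyl)-3a,7a-dimethyloctahydro-4H-inden-4-one (CNP0190381.3) | COc1cc(C)c(O)c(C/C=C(\C)C[C@@]2(O)C[C@@]3(C)CCC[C@@]3(C)C(=O)[C@@H]2CC(C)(C)O)c1 | target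

**Step count and risks**

Total: 13 steps. Longest linear sequence: 8 steps (steps 1–6, 12, 13); the arene branch is steps 7–11.

Most likely to fail, first: step 6. Closure of a tertiary radical onto C≡N in the 6-exo mode is slow (roughly 10^2–10^3 per second), and the same radical can close 6-exo onto the propargyl alkyne, which is intrinsically the faster acceptor; simple reduction of the radical also competes. If the alkyne-closed or reduced products dominate, the acceptor is changed to an aldehyde, which takes up alkyl radicals about a thousand times faster than an alkyne. This fallback sets out from 13 and comes back at 15. Both tertiary hydroxyls of 13 are silylated (Et3SiOTf, 2,6-lutidine) to the bis(triethylsilyl) ether F1, which also prevents lactol formation later. i-Bu2AlH at −78 °C reduces the nitrile to the aldehyde F2. The same Fe(acac)3/PhSiH3 conditions then close the C3a radical onto the aldehyde carbon (precedent: hydrogen-atom-transfer cyclisations onto ketones) to give the ring-closed C4 carbinol F3, again cis-fused. Dess–Martin periodinane oxidises it to the ketone F4, and HF·pyridine returns 15.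

Second: step 4. Reagent control at C6 on a β-ketonitrile is untested; the acidic CH2 or a weak small/large distinction could erode the ratio, and the bicyclic core offers no substrate bias to fall back on later. If the ratio is poor, reagent control is given up and the propargyl group is added after ring closure, which also removes the alkyne from the radical step. This fallback sets out from 6 and comes back at 15. Epoxide 11 is opened by lithioacetonitrile 8 to 4-hydroxy-4-methylpentanenitrile F5, which is silylated to the triethylsilyl ether F6. Its lithio derivative F7 acylates 6 to the β-ketonitrile F8. The iron-hydride cyclisation of step 6 gives, through the enaminone F9 and hydrolysis, the bicyclic 1,3-dione F10. Indium-mediated Barbier propargylation (propargyl bromide, In powder, THF/H2O) at the less hindered C6 carbonyl gives the ketol F11 together with its C5,C6-epimer F12; about 1:1 is expected, and the two are separated by chromatography. HF·pyridine converts F11 into 15.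

Third: step 12. Me3Al may add to the C4 ketone or trigger retro-aldol cleavage through the C6 aluminium alkoxide. If so, the ketone is taken out of play for the coupling. This fallback sets out from 15 and comes back at 24. LiAlH4 reduces 15 to the triol F13; the same carboalumination gives the alane F14, and coupling with 22 gives the aryl-coupled triol F15. Dess–Martin periodinane oxidises its only secondary alcohol to give 24.

**Further compounds**

F1 | step 6 | (3R)-3-{[(1R)-1,2-dimethylcyclopent-2-en-1-yl]methyl}-2-{2-methyl-2-[(triethylsilyl)oxy]propyl}-3-[(triethylsilyl)oxy]hex-5-ynenitrile | C#CC[C@](O[Si](CC)(CC)CC)(C(CC(C)(C)O[Si](CC)(CC)CC)C#N)C[C@@]1(C)CCC=C1C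
F2 | step 6 | (3R)-3-{[(1R)-1,2-dimethylcyclopent-2-en-1-yl]methyl}-2-{2-methyl-2-[(triethylsilyl)oxy]propyl}-3-[(triethylsilyl)oxy]hex-5-ynal | C#CC[C@](O[Si](CC)(CC)CC)(C(CC(C)(C)O[Si](CC)(CC)CC)C=O)C[C@@]1(C)CCC=C1C
F3 | step 6 | (3aR,6R,7aR)-3a,7a-dimethyl-5-{2-methyl-2-[(triethylsilyl)oxy]propyl}-6-(prop-2-yn-1-yl)-6-[(triethylsilyl)oxy]octahydro-1H-inden-4-ol | C#CC[C@@]1(O[Si](CC)(CC)CC)C[C@@]2(C)CCC[C@@]2(C)C(O)C1CC(C)(C)O[Si](CC)(CC)CC
F4 | step 6 | (3aR,5R,6R,7aR)-3a,7a-dimethyl-5-{2-methyl-2-[(triethylsilyl)oxy]propyl}-6-(prop-2-yn-1-yl)-6-[(triethylsilyl)oxy]octahydro-4H-inden-4-one | C#CC[C@@]1(O[Si](CC)(CC)CC)C[C@@]2(C)CCC[C@@]2(C)C(=O)[C@@H]1CC(C)(C)O[Si](CC)(CC)CC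
F5 | step 4 | 4-hydroxy-4-methylpentanenitrile | CC(C)(O)CCC#N
F6 | step 4 | 4-methyl-4-[(triethylsilyl)oxy]pentanenitrile | CC[Si](CC)(CC)OC(C)(C)CCC#N
F7 | step 4 | 2-lithio-4-methyl-4-[(triethylsilyl)oxy]pentanenitrile | CC[Si](CC)(CC)OC(C)(C)CC([Li])C#N
F8 | step 4 | 2-{[(1R)-1,2-dimethylcyclopent-2-en-1-yl]acetyl}-4-methyl-4-[(triethylsilyl)oxy]pentanenitrile | CC[Si](CC)(CC)OC(C)(C)CC(C#N)C(=O)C[C@@]1(C)CCC=C1C
F9 | step 4 | (3aR,7aR)-4-amino-3a,7a-dimethyl-5-{2-methyl-2-[(triethylsilyl)oxy]propyl}-1,2,3,3a,7,7a-hexahydro-6H-inden-6-one | O=C1C[C@@]2(C)CCC[C@@]2(C)C(N)=C1CC(C)(C)O[Si](CC)(CC)CC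
F10 | step 4 | (3aR,7aR)-3a,7a-dimethyl-5-{2-methyl-2-[(triethylsilyl)oxy]propyl}hexahydro-1H-indene-4,6(5H,7H)-dione | O=C1C[C@@]2(C)CCC[C@@]2(C)C(=O)C1CC(C)(C)O[Si](CC)(CC)CC
F11 | step 4 | (3aR,5R,6R,7aR)-6-hydroxy-3a,7a-dimethyl-5-{2-methyl-2-[(triethylsilyl)oxy]propyl}-6-(prop-2-yn-1-yl)octahydro-4H-inden-4-one | C#CC[C@@]1(O)C[C@@]2(C)CCC[C@@]2(C)C(=O)[C@@H]1CC(C)(C)O[Si](CC)(CC)CC
F12 | step 4 | (3aR,5S,6S,7aR)-6-hydroxy-3a,7a-dimethyl-5-{2-methyl-2-[(triethylsilyl)oxy]propyl}-6-(prop-2-yn-1-yl)octahydro-4H-inden-4-one | C#CC[C@]1(O)C[C@@]2(C)CCC[C@@]2(C)C(=O)[C@H]1CC(C)(C)O[Si](CC)(CC)CC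
F13 | step 12 | (3aR,5S,6R,7aR)-5-(2-hydroxy-2-methylpropyl)-3a,7a-dimethyl-6-(prop-2-yn-1-yl)octahydro-1H-indene-4,6-diol | C#CC[C@@]1(O)C[C@@]2(C)CCC[C@@]2(C)C(O)[C@@H]1CC(C)(C)O
F14 | step 12 | (E)-alkenyl(dimethyl)alane of F13 (hydroxyls as dimethylaluminium alkoxides) | C[Al](C)/C=C(\C)C[C@@]1(O[Al](C)C)C[C@@]2(C)CCC[C@@]2(C)C(O[Al](C)C)[C@@H]1CC(C)(C)O[Al](C)C
F15 | step 12 | (3aR,5S,6R,7aR)-5-(2-hydroxy-2-methylpropyl)-6-{(2E)-4-[5-methoxy-2-(methoxymethoxy)-3-methylphenyl]-2-methylbut-2-en-1-yl}-3a,7a-dimethyloctahydro-1H-indene-4,6-diol | COCOc1c(C)cc(OC)cc1C/C=C(\C)C[C@@]2(O)C[C@@]3(C)CCC[C@@]3(C)C(O)[C@@H]2CC(C)(C)O
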